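Assumption: the target has no stereocentre (the bridging CH carries two identical aryl groups), so the compound itself is the goal; 6-methylheptanal is taken as a purchasable flavour-grade aldehyde.

**Retrosynthetic overview**
- 12 ⇒ 8: both aryl-O–C(CH3)2 bonds are cut; they form last by double Markovnikov hydroalkoxylation of two prenyl groups, with site control from a transient bis-boronate clip (new step).
- 8 ⇒ 2 × 5 + 6: the alkylidene bridge is made at the only free ring carbon of the prenylated acylphloroglucinol.
- 5 ⇒ 3 + prenyl bromide; 3 ⇒ phloroglucinol + isobutyryl chloride.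
- Ring order: the two arenes come from phloroglucinol; the two dihydropyran rings are closed together in the final step.

**Step 1**
Reactants: 1 phloroglucinol; 2 isobutyryl chloride
Product: 3 2-methyl-1-(2,4,6-trihydroxyphenyl)propan-1-one
Conditions: AlCl3 (3.5 equiv), PhNO2/CH2Cl2, 0 → 60 °C; ice/aq HCl work-up
Reagents that add atoms: none
Why: Friedel–Crafts acylation of the C3-symmetric triol gives a single monoketone, and the aluminium-chelated aryl ketone is deactivated toward a second acylation.

**Step 2**
Reactants: 3 2-methyl-1-(2,4,6-trihydroxyphenyl)propan-1-one; 4 prenyl bromide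
Product: 5 2-methyl-1-[2,4,6-trihydroxy-3-(3-methylbut-2-en-1-yl)phenyl]propan-1-one
Conditions: 4 (1.0 equiv), KOH (1.0 equiv), H2O, 0 °C → rt; chromatography
Reagents that add atoms: none
Why: C-alkylation of the ambident phloroglucinolate (SN2 on the primary allylic bromide, with water hydrogen-bonding the phenoxide oxygens and steering attack to carbon); one equivalent of bromide and base limits it to mono-prenylation, and the two free ring positions of 3 are equivalent.

**Step 3**
Reactants: 5 2-methyl-1-[2,4,6-trihydroxy-3-(3-methylbut-2-en-1-yl)phenyl]propan-1-one (2 equiv); 6 6-methylheptanal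
Product: 8 1,1-bis[3-isobutyryl-2,4,6-trihydroxy-5-(3-methylbut-2-en-1-yl)phenyl]-6-methylheptane, via o-quinone methide 7 (not isolated)
Conditions: 6 (0.5 equiv), ethylenediammonium diacetate (20 mol %), THF, 40 °C
Reagents that add atoms: none
Why: 2:1 phenol–aldehyde condensation of Knoevenagel–Michael type: the amine salt condenses 6 at the single free ring carbon of 5 to give o-quinone methide 7, which a second molecule of 5 captures at carbon; the buffer is too weakly acidic to touch the prenyl groups, and the new methine bears two identical aryls so it is not a stereocentre.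

**Step 4**
Reactants: 8 1,1-bis[3-isobutyryl-2,4,6-trihydroxy-5-(3-methylbut-2-en-1-yl)phenyl]-6-methylheptane; 9 phenylboronic acid (2.05 equiv)
Product: 12 target CNP0275635.0, via bis-boronate clip 10 (not isolated), via cyclised bis-boronate 11 (not isolated)
Conditions: PhMe, Dean–Stark, reflux; cool, Tf2NH (10 mol %), 40 °C; then MeOH/1 M aq HCl, rt
Reagents that add atoms: none
Why: Proposed new method: a transient boronate clip makes the ring closure site-selective, because only the four phenols flanking the methine bridge can be spanned pairwise by one boron (their O···O distance across the bridge, about 2.6 Å, is that of the native inter-ring hydrogen bonds) and each boron is further pinned by the neighbouring acyl C=O as a six-membered O,O-chelate, so after full dehydration the only free OH groups are the two lying between acyl and prenyl; catalytic Tf2NH then protonates each trisubstituted alkene to the tertiary cation (Markovnikov), the free phenol captures it 6-endo to forge both O–C(CH3)2 bonds, and mild aqueous methanolysis releases the four phenols; the boron-bound oxygens are poor nucleophiles and the clip also blocks xanthene formation and acid cleavage of the bridge; the closest known reaction types are acid-catalysed cyclisation of o-prenylphenols to 2,2-dimethylchromans (intramolecular hydroalkoxylation) and boronic esters as transient protecting groups for diols; no stereocentre is formed.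

**Compound list**
1 | phloroglucinol (benzene-1,3,5-triol) | Oc1cc(O)cc(O)c1 | starting material
2 | isobutyryl chloride (2-methylpropanoyl chloride) | CC(C)C(=O)Cl | starting material
3 | 2-methyl-1-(2,4,6-trihydroxyphenyl)propan-1-one (phlorisobutyrophenone) | CC(C)C(=O)c1c(O)cc(O)cc1O | intermediate
4 | prenyl bromide (1-bromo-3-methylbut-2-ene) | CC(C)=CCBr | starting material
5 | 2-methyl-1-[2,4,6-trihydroxy-3-(3-methylbut-2-en-1-yl)phenyl]propan-1-one | CC(C)C(=O)c1c(O)cc(O)c(CC=C(C)C)c1O | intermediate
6 | 6-methylheptanal | CC(C)CCCCC=O | starting material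
7 | o-quinone methide from 5 and 6: 3,5-dihydroxy-2-isobutyryl-6-(6-methylheptylidene)-4-(3-methylbut-2-en-1-yl)cyclohexa-2,4-dien-1-one (exocyclic C=C geometry not fixed, since tautomerism of the flanking OH/C=O pair interconverts E and Z) | CC(C)CCCCC=C1C(=O)C(C(=O)C(C)C)=C(O)C(CC=C(C)C)=C1O | intermediate (not isolated)
8 | 1,1-bis[3-isobutyryl-2,4,6-trihydroxy-5-(3-methylbut-2-en-1-yl)phenyl]-6-methylheptane | CC(C)CCCCC(c1c(O)c(CC=C(C)C)c(O)c(C(=O)C(C)C)c1O)c1c(O)c(CC=C(C)C)c(O)c(C(=O)C(C)C)c1O | intermediate
9 | phenylboronic acid | OB(O)c1ccccc1 | starting material (recoverable template)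
10 | bis(phenylboronate) of 8: each PhB bridges, across the methine, the acyl-side phenol O of one ring and the prenyl-side phenol O of the other (two eight-membered dioxaborocine rings; each B also takes a dative bond from the adjacent isobutyryl C=O, not drawn); the two OH groups between acyl and prenyl are free | CC(C)CCCCC1c2c(O3)c(CC=C(C)C)c(O)c(C(=O)C(C)C)c2OB(c4ccccc4)Oc5c(CC=C(C)C)c(O)c(C(=O)C(C)C)c(OB3c6ccccc6)c51 | intermediate (not isolated)
11 | the same bis(phenylboronate) after ring closure: each free OH has added to its prenyl group to give a 2,2-dimethyl-3,4-dihydro-2H-pyran ring | CC(C)CCCCC1c2c(O3)c4CCC(C)(C)Oc4c(C(=O)C(C)C)c2OB(c5ccccc5)Oc6c7CCC(C)(C)Oc7c(C(=O)C(C)C)c(OB3c8ccccc8)c61 | intermediate (not isolated)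
12 | CNP0275635.0: 1,1'-[(6-methylheptane-1,1-diyl)bis(5,7-dihydroxy-2,2-dimethyl-3,4-dihydro-2H-chromene-6,8-diyl)]bis(2-methylpropan-1-one), achiral | CC(C)CCCCC(c1c(O)c2c(c(C(=O)C(C)C)c1O)OC(C)(C)CC2)c1c(O)c2c(c(C(=O)C(C)C)c1O)OC(C)(C)CC2 | target

**Totals**
Total steps: 4. Longest linear sequence: 4 (from phloroglucinol).

**Steps most likely to fail**

Step 4 (proposed new step). The clip may form incompletely or in a mode that leaves a bridge-side phenol free, which would give regioisomeric chromans. The fallback uses known chemistry, sets out from 5 and comes back at 12.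
- Tosylation of 5 (TsCl 2.1 equiv, K2CO3, acetone, rt) caps the two more accessible phenols and leaves only the hindered, chelated OH between acyl and prenyl, giving 2-hydroxy-3-prenyl-4,6-bis(tosyloxy)isobutyrophenone F1.
- Amberlyst-15 in toluene at 80 °C closes the only possible chroman, 8-isobutyryl-2,2-dimethylchroman-5,7-diyl bis(4-methylbenzenesulfonate) F2.
- KOH in MeOH/H2O at reflux removes both sulfonates to give 8-isobutyryl-5,7-dihydroxy-2,2-dimethylchroman F3.
- Two equivalents of F3 and 6 with cat. p-TsOH in CH2Cl2 bridge at C6, the only free ring carbon, to give 12.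
- This costs three extra steps.

Step 3. Risks are self-aldol of the enolisable aldehyde and interception of 7 by a prenyl alkene. The fallback sets out from 5 and comes back at 8 by a stepwise Mannich route.
- 5, 6 and morpholine (1 equiv each, EtOH, rt) give the isolable Mannich base 2-methyl-1-{2,4,6-trihydroxy-3-[6-methyl-1-(morpholin-4-yl)heptyl]-5-(3-methylbut-2-en-1-yl)phenyl}propan-1-one F4.
- Heating F4 with a second equivalent of 5 in toluene at 80 °C expels morpholine and delivers 8.

Step 2. Risks are bis-prenylation, O-prenylation and a modest yield. The fallback sets out from 3 and comes back at 5.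
- It replaces phenolate alkylation with electrophilic (Friedel–Crafts) prenylation: 3 with 2-methylbut-3-en-2-ol and BF3·OEt2 in dioxane at rt, stopped early before chroman formation.
- This makes no new compound (F0).

**Further compounds**
F1 | step 4 | 1-[2-hydroxy-3-(3-methylbut-2-en-1-yl)-4,6-bis(tosyloxy)phenyl]-2-methylpropan-1-one | CC(C)C(=O)c1c(OS(=O)(=O)c2ccc(C)cc2)cc(OS(=O)(=O)c2ccc(C)cc2)c(CC=C(C)C)c1O
F2 | step 4 | 8-isobutyryl-2,2-dimethyl-3,4-dihydro-2H-chromene-5,7-diyl bis(4-methylbenzenesulfonate) | CC(C)C(=O)c1c(OS(=O)(=O)c2ccc(C)cc2)cc(OS(=O)(=O)c2ccc(C)cc2)c2CCC(C)(C)Oc12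
F3 | step 4 | 1-(5,7-dihydroxy-2,2-dimethyl-3,4-dihydro-2H-chromen-8-yl)-2-methylpropan-1-one | CC(C)C(=O)c1c(O)cc(O)c2CCC(C)(C)Oc12
F4 | step 3 | 2-methyl-1-{2,4,6-trihydroxy-3-[6-methyl-1-(morpholin-4-yl)heptyl]-5-(3-methylbut-2-en-1-yl)phenyl}propan-1-one (racemic) | CC(C)CCCCC(N1CCOCC1)c1c(O)c(CC=C(C)C)c(O)c(C(=O)C(C)C)c1O
F0 | step 2 | none | none
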